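Compounds are numbered 1–30 in the order they appear in the steps; 30 is the target.

## Analysis of the target

Compound 30 is a 3,4-dihydroisocoumarin: ring A is fused to a six-membered lactone (C1 carbonyl, O2, C3, C4, C4a, C8a) whose C3 is a hemiketal carbon bearing a hydroxyl and a CH2O arm, and that arm is acylated by ring B, 2,4-dihydroxy-5,6-dimethylbenzoic acid. Ring A is pentasubstituted: the lactone carbonyl on C8a, a chelated hydroxyl on C8, hydrogen on C7, methoxy on C6, methyl on C5 and the C4 methine on C4a. The two stereocentres are adjacent, C3 (R) and C4 (S); the C3 hydroxyl and the C4 methyl are trans, which in the half-chair lets both sit axial (anomeric hydroxyl, C4 methyl turned away from the peri C5 methyl) with the acyloxymethyl arm equatorial. C3 is a lactol carbon that opens to keto acid 29, so its configuration should follow from equilibration and only C4 has to be set by an asymmetric step. In the open form C4 is benzylic and α to a ketone, so once the C3 carbonyl exists this centre is at risk under acid or base; the lactol, the three free phenols on electron-rich rings and the ester of a doubly ortho-substituted benzoic acid are the other sensitive points. The difficulty lies in the regiochemistry of a crowded ring A with one free and one methylated oxygen, in joining it to C4 next to the C5 methyl, and in keeping C4 intact. The route rests on reading ring A as two pieces: C8(O)–C7(H)–C6(OMe)–C5(CH3) has the substitution of a 1,3-dioxygenated penta-1,3-diene, and the C4a–C8a edge, with the side chain on one carbon and the carboxyl on the other, is an alk-2-ynoate whose propargylic carbon is C4.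

## Retrosynthetic reasoning

**Lactol (O2–C3).** Target 30 is the ring tautomer of keto acid 29, so the bond between the carboxyl oxygen and C3 is cut first. Acid 29 is traced to ketone 28, in which the acid and all three phenols are benzylated. One neutral hydrogenolysis then frees four groups, and the lactol closes without C4 meeting acid or base.

**Oxidation level at C3 (28 to 25).** Ketone 28 is taken back to alcohol 27, silyl ether 26 and phenol 25. C3 is carried as a protected secondary alcohol because a ketone there would make C4 acidic through every earlier step. The C8 phenol is capped as a benzyl ether so that the oxidation meets no free phenol, and that benzyl group leaves in the last step at no extra cost.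

**Ring A (C4a–C5 and C8–C8a).** Phenol 25 is cut into ynoate 17 and diene 22, with cycloadduct 23 and silyl ether 24 as unisolated stages. These two bonds are chosen because cutting them removes all six ring A substituents at once with the methoxy and hydroxyl already differentiated. The alternative of attaching a finished pentasubstituted arene to C4 would need a bond between a di-ortho-substituted aryl carbon and a secondary stereogenic carbon. The forward step has to control only regiochemistry, and C4 rides through as a propargylic centre.

**Carboxyl carbon (C1–C8a).** Ynoate 17 comes from terminal alkyne 15 through acetylide 16 and a chloroformate, so the lactone carbonyl carbon enters as a benzyl ester that hydrogenolysis can later remove. Alkyne 15 is the silyl ether of alcohol 14.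

**Ester C–O bond to ring B.** Hydroxy ester 14 is cut into acid 5, used as acyl chloride 13, and diol 12. Ring B is attached early, while the only competing nucleophile is a hindered secondary hydroxyl, and it then serves as the protecting group of the primary oxygen.

**C4–C(sp) bond and the stereocentre.** Diol 12 comes from silylalkyne 11, which is cut at the bond between C4 and the alkyne carbon into epoxy alcohol 7 and alkynylalane 10 (from alkyne 8 through acetylide 9). Epoxide 7 comes from alcohol 6 by asymmetric epoxidation. Inversion at the methyl-bearing epoxide carbon turns a reagent-controlled epoxide into the C4 configuration.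

**Ring B acid.** Acid 5 is taken back through aldehydes 4 and 3 to resorcinol 1, cutting the bond between ring B and its carboxyl carbon; iminium salt 2 is the unisolated stage. Formylation is used because it goes para to one hydroxyl and ortho to the other, which is the position required.

**Diene.** Diene 22 is the silyl dienol ether of enoate 20 (through dienolate 21), and 20 is the enol ether of keto ester 18 (through ketal 19). The ethyl group of 18 supplies the C5 methyl and its terminus.

## Alternatives that were turned down

**Alternative 1:** The disconnection is the C4a–C8a bond, with ring A traced back to an open polyketide-type chain, diketo-dioxinone A2.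
- Forward key step: thermolysis of A2 in the presence of the alcohol that supplies the benzyl ester would open the dioxinone to an acylketene and trap it as a triketo ester. The C8a methylene would then add to the C4a ketone and the aldol product would dehydrate to resorcylate A1.
- For it: the ring closure is mild and metal-free, the substitution pattern is dictated by the chain, and the C5 methyl is carried in as a chain branch.
- Against it: in A2 the C4 centre sits α to the very ketone that must act as aldol acceptor, and β to a dioxolane oxygen, so enolisation invites epimerisation and β-elimination. That ketone is branched on both sides, so the aldol is slow and other cyclisation modes of the triketide can compete. A1 has both phenols free and its side chain as an acetonide, so O-methylation at C6, acetonide removal, acylation with acid 5 and oxidation at C3 all still follow.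
- Comparison: Alternative 1 is stronger on the mildness of the ring-forming event, which needs no sealed-tube cycloaddition. The chosen route offers instead a C4 centre that is never next to a carbonyl until the penultimate step, and a ring A that emerges with OMe and OH already told apart.

**Alternative 2:** The disconnection is the C1–O2 and O2–C3 pair, which contracts the lactol ring to indanone α-ketol A4.
- Forward key step: a peracid would insert oxygen between the carbonyl and the hydroxylated quaternary carbon, or a periodate-type cleavage of the α-ketol would give the keto acid, which recloses; either way lactol A3 results.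
- For it: A3 needs only hydrogenolysis, the C3 oxidation level arrives directly, and no free hydroxy ester that could lactonise is ever formed. On this endgame point Alternative 2 is stronger than the chosen route.
- Against it: it leaves the real problem untouched. The pentasubstituted ring A still has to be made, now fused to a cyclopentanone whose C3 methyl is pressed against the C4 methyl. A4 also needs an enantioselective indanone synthesis, a hydroxymethyl and a hydroxyl placed on C2, and acylation with the hindered acid 5. In the peracid mode the electron-rich aryl group can migrate in competition, and both arenes are open to oxidation.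
- Comparison: reaching A4 should take clearly more steps than reaching ynoate 17. The chosen route makes ring A and joins it to C4 in one operation and pays for this with a four-step endgame.

**Alternative 3:** The disconnection is the C1'–C2' and C5'–C6' pair of ring B.
- Forward key step: diene A7 would add to the but-2-ynoate ester A6 and lose methanol to give keto ester A5 with the ring B phenols free.
- For it: the ester bond is made from an unhindered alkynoic acid before the ortho substituents exist, and ring B needs no benzyl ethers. On these two points it is stronger than the chosen route, which must force a doubly ortho-substituted acyl chloride onto the diol in step 7.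
- Against it: the cycloaddition is spent on the easy ring, since acid 5 is three routine steps from resorcinol 1. Ring A, with the stereocentre attached, still has to be built by other means before A6 exists. A6 also carries the C3 ketone, so C4 would be α to a carbonyl and benzylic while heated with a nucleophilic silyl ketene acetal that can add to that ketone.
- Comparison: the chosen route accepts one hindered acylation and two extra benzyl groups in exchange for using the key step on the difficult ring and running it before the epimerisable ketone exists.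

Key step: step 12

Remark on the chemistry: C3 of 30 is assumed to equilibrate through keto acid 29, so its (R) configuration is taken as the thermodynamic outcome of ring closure and not as something a reagent sets.

## Steps

**Step 1**
Reactants: 1 4,5-dimethylbenzene-1,3-diol (4,5-dimethylresorcinol)
Product: 3 2,4-dihydroxy-5,6-dimethylbenzaldehyde, via aryl iminium chloride 2 (not isolated)
Conditions: POCl3, DMF, MeCN, 0 °C to rt; then H2O, 50 °C
Reagents that add atoms: N,N-dimethylformamide CN(C)C=O; water O
Why: Vilsmeier–Haack formylation; the chloroiminium electrophile attacks the ring position para to one hydroxyl and ortho to the other, which is less hindered than the position between the two hydroxyls, and hydrolysis of iminium salt 2 releases the aldehyde.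

**Step 2**
Reactants: 3 2,4-dihydroxy-5,6-dimethylbenzaldehyde
Product: 4 2,4-bis(benzyloxy)-5,6-dimethylbenzaldehyde
Conditions: BnBr (2.5 equiv), K2CO3, DMF, 60 °C
Reagents that add atoms: benzyl bromide BrCc1ccccc1
Why: Williamson etherification; the para hydroxyl reacts first and the hydrogen-bonded ortho hydroxyl follows with excess halide and heat.

**Step 3**
Reactants: 4 2,4-bis(benzyloxy)-5,6-dimethylbenzaldehyde
Product: 5 2,4-bis(benzyloxy)-5,6-dimethylbenzoic acid
Conditions: NaClO2, NaH2PO4, 2-methylbut-2-ene, t-BuOH/THF/H2O, rt
Reagents that add atoms: sodium chlorite [Na+].[O-]Cl=O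
Why: Pinnick oxidation; chlorous acid converts the hindered, electron-rich aldehyde to the acid without touching the benzyl ethers, and the alkene removes hypochlorous acid before it can chlorinate the ring.

**Step 4**
Reactants: 6 (E)-but-2-en-1-ol
Product: 7 [(2S,3S)-3-methyloxiran-2-yl]methanol
Conditions: Ti(OiPr)4 (cat.), L-(+)-diethyl tartrate (cat.), t-BuOOH (anhydrous), 4 Å MS, CH2Cl2, −20 °C; non-aqueous work-up, distillation
Reagents that add atoms: tert-butyl hydroperoxide CC(C)(C)OO
Why: Sharpless asymmetric epoxidation; the titanium tartrate complex binds the allylic alkoxide and the hydroperoxide and delivers oxygen to one face of the (E)-alkene, the L-(+)-tartrate giving the (2S,3S)-epoxide. This fixes the carbon that becomes C4.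

**Step 5**
Reactants: 8 ethynyltrimethylsilane; 7 [(2S,3S)-3-methyloxiran-2-yl]methanol
Product: 11 (2R,3S)-3-methyl-5-(trimethylsilyl)pent-4-yne-1,2-diol, via lithium (trimethylsilyl)acetylide 9 (not isolated), via diethyl[(trimethylsilyl)ethynyl]aluminium 10 (not isolated)
Conditions: 8, n-BuLi, toluene, 0 °C; Et2AlCl, 0 °C; then 7 (alane 3 equiv), toluene/CH2Cl2, 0 °C to rt; aq. potassium sodium tartrate
Reagents that add atoms: none
Why: Hydroxyl-directed opening of a 2,3-epoxy alcohol by an alkynylalane: the substrate binds as an aluminium alkoxide that activates the epoxide, and the alkynyl group is transferred to C3 with inversion (SN2) to give the 1,2-diol. C3 becomes (S); untouched C2 is now called (R) only because the substituent priorities change.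

**Step 6**
Reactants: 11 (2R,3S)-3-methyl-5-(trimethylsilyl)pent-4-yne-1,2-diol
Product: 12 (2R,3S)-3-methylpent-4-yne-1,2-diol
Conditions: K2CO3 (cat.), MeOH, rt
Reagents that add atoms: none
Why: Methoxide-mediated protodesilylation of the alkynylsilane; nothing else in the diol reacts, and doing it here keeps methoxide away from the later esters and silyl ether.

**Step 7**
Reactants: 5 2,4-bis(benzyloxy)-5,6-dimethylbenzoic acid; 12 (2R,3S)-3-methylpent-4-yne-1,2-diol
Product: 14 (2R,3S)-2-hydroxy-3-methylpent-4-yn-1-yl 2,4-bis(benzyloxy)-5,6-dimethylbenzoate, via acid chloride 13 (not isolated)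
Conditions: 5, (COCl)2, DMF (cat.), CH2Cl2, 0 °C to rt; concentrate; then 12 (1.2 equiv), Et3N, DMAP (cat.), CH2Cl2, −20 to 0 °C
Reagents that add atoms: none
Why: Acyl chloride formation followed by DMAP-catalysed acylation; the doubly ortho-substituted aroyl chloride should react far faster at the primary hydroxyl than at the secondary one next to the branched C3, and a slight excess of diol suppresses diacylation.

**Step 8**
Reactants: 14 (2R,3S)-2-hydroxy-3-methylpent-4-yn-1-yl 2,4-bis(benzyloxy)-5,6-dimethylbenzoate
Product: 15 (2R,3S)-3-methyl-2-(triethylsilyloxy)pent-4-yn-1-yl 2,4-bis(benzyloxy)-5,6-dimethylbenzoate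
Conditions: Et3SiOTf, 2,6-lutidine, CH2Cl2, −78 to 0 °C
Reagents that add atoms: triethylsilyl trifluoromethanesulfonate CC[Si](CC)(CC)OS(=O)(=O)C(F)(F)F
Why: Silylation of the secondary alcohol with a silyl triflate and a hindered pyridine base, fast enough at low temperature to outrun acyl migration; the triethylsilyl ether should survive the acetylide and thermal steps yet yield to buffered fluoride.

**Step 9**
Reactants: 15 (2R,3S)-3-methyl-2-(triethylsilyloxy)pent-4-yn-1-yl 2,4-bis(benzyloxy)-5,6-dimethylbenzoate
Product: 17 benzyl (4S,5R)-6-{[2,4-bis(benzyloxy)-5,6-dimethylbenzoyl]oxy}-4-methyl-5-(triethylsilyloxy)hex-2-ynoate, via lithium acetylide 16 (not isolated)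
Conditions: LiN(SiMe3)2 (1.0 equiv), THF, −78 °C; ClCO2Bn, −78 to −40 °C; aq. NH4Cl at −40 °C
Reagents that add atoms: benzyl chloroformate O=C(Cl)OCc1ccccc1
Why: Deprotonation of the terminal alkyne and C-acylation of the lithium acetylide with a chloroformate; the silylamide is strong enough for the alkyne but too weak and hindered to metalate the ortho methyl of ring B or to attack either ester. A cold quench guards against propargyl–allenyl isomerisation at C4.

**Step 10**
Reactants: 18 methyl 3-oxopentanoate
Product: 20 methyl (2E)-3-methoxypent-2-enoate, via dimethyl ketal 19 (not isolated)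
Conditions: HC(OMe)3, H2SO4 (cat.), MeOH, rt; then distillation
Reagents that add atoms: trimethyl orthoformate COC(OC)OC
Why: Acid-catalysed ketalisation with the orthoester and loss of methanol on distillation give the conjugated enol ether; the (E)-isomer, with methoxy trans to the ester, is the thermodynamic product.

**Step 11**
Reactants: 20 methyl (2E)-3-methoxypent-2-enoate
Product: 22 (3Z)-1,3-dimethoxy-1-(trimethylsilyloxy)penta-1,3-diene, via lithium dienolate 21 (not isolated)
Conditions: LiN(iPr)2, THF, −78 °C; Me3SiCl, −78 °C to rt; pentane, filtration under Ar, distillation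
Reagents that add atoms: chlorotrimethylsilane C[Si](C)(C)Cl
Why: Kinetic γ-deprotonation of the β-methoxy enoate at the CH2 cis to the ester, then O-silylation of the extended enolate, gives the vinylketene acetal. The geometry of either double bond (the ketene acetal end is expected as a mixture) has no consequence for the arene formed from it.

**Step 12**
Reactants: 17 benzyl (4S,5R)-6-{[2,4-bis(benzyloxy)-5,6-dimethylbenzoyl]oxy}-4-methyl-5-(triethylsilyloxy)hex-2-ynoate; 22 (3Z)-1,3-dimethoxy-1-(trimethylsilyloxy)penta-1,3-diene
Product: 25 benzyl 2-[(2S,3R)-4-{[2,4-bis(benzyloxy)-5,6-dimethylbenzoyl]oxy}-3-(triethylsilyloxy)butan-2-yl]-6-hydroxy-4-methoxy-3-methylbenzoate, via cyclohexadiene cycloadduct 23 (not isolated), via aryl trimethylsilyl ether 24 (not isolated)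
Conditions: 22 (4 equiv), BHT (cat.), toluene, sealed tube, 120 °C; then SiO2, wet EtOAc, rt
Reagents that add atoms: none
Why: This is a normal-electron-demand Diels–Alder reaction between the electron-rich vinylketene acetal 22 and the electron-poor triple bond of 17, the established way of turning alkynoates into salicylates with 1-alkoxy-1-silyloxydienes. Bond formation is asynchronous: the CH(CH3) terminus of 22 (largest HOMO coefficient) bonds to the β-carbon of the ynoate (largest LUMO coefficient), giving C4a–C5, and the ketene-acetal carbon then bonds to the α-carbon, giving C8–C8a and cyclohexa-1,4-diene 23. The six-membered carbocycle is therefore closed by an intermolecular [4+2] cycloaddition, suprafacial on both partners; in the stepwise limit the second bond is a 6-exo-trig attack of the allenolate α-carbon on the oxocarbenium carbon. Loss of methanol across the ring (OMe from the ketal carbon, H from C5) aromatises 23 to silyl ether 24, whose labile aryl O–Si bond is hydrolysed on silica to the C8 phenol, while the enol ether oxygen, which is not on an sp3 carbon, stays as the C6 methoxy group. No stereocentre is created: the sp3 carbon at C5 of 23 disappears on aromatisation, and the propargylic C4 centre carries no acidifying group and meets only neutral, aprotic conditions, so it should pass unchanged into the benzylic position. The selectivity the step needs is regiochemical, and it is secured by the matched polarisation of the partners: both oxygen substituents of 22 push electron density to its methyl-bearing terminus and the ester of 17 makes the β-carbon the electrophilic site. Because both bond-forming carbons are substituted the reaction should be slow, hence the excess diene and the sealed tube.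

**Step 13**
Reactants: 25 benzyl 2-[(2S,3R)-4-{[2,4-bis(benzyloxy)-5,6-dimethylbenzoyl]oxy}-3-(triethylsilyloxy)butan-2-yl]-6-hydroxy-4-methoxy-3-methylbenzoate
Product: 26 benzyl 6-(benzyloxy)-2-[(2S,3R)-4-{[2,4-bis(benzyloxy)-5,6-dimethylbenzoyl]oxy}-3-(triethylsilyloxy)butan-2-yl]-4-methoxy-3-methylbenzoate
Conditions: BnBr, K2CO3, Bu4NI (cat.), DMF, 50 °C
Reagents that add atoms: benzyl bromide BrCc1ccccc1
Why: Williamson etherification of the hydrogen-bonded phenol; it removes the only free phenol before the oxidation of step 15 and adds a group that leaves in the final hydrogenolysis. The silyl ether and both esters are inert to carbonate in DMF.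

**Step 14**
Reactants: 26 benzyl 6-(benzyloxy)-2-[(2S,3R)-4-{[2,4-bis(benzyloxy)-5,6-dimethylbenzoyl]oxy}-3-(triethylsilyloxy)butan-2-yl]-4-methoxy-3-methylbenzoate
Product: 27 benzyl 6-(benzyloxy)-2-[(2S,3R)-4-{[2,4-bis(benzyloxy)-5,6-dimethylbenzoyl]oxy}-3-hydroxybutan-2-yl]-4-methoxy-3-methylbenzoate
Conditions: HF·pyridine, pyridine, THF, 0 °C; crude product used at once
Reagents that add atoms: none
Why: Fluoride-mediated cleavage of the triethylsilyl ether under pyridine-buffered, non-basic conditions; no alkoxide is formed, so lactonisation onto the doubly ortho-substituted benzyl ester and acyl migration should stay slow.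

**Step 15**
Reactants: 27 benzyl 6-(benzyloxy)-2-[(2S,3R)-4-{[2,4-bis(benzyloxy)-5,6-dimethylbenzoyl]oxy}-3-hydroxybutan-2-yl]-4-methoxy-3-methylbenzoate
Product: 28 benzyl 6-(benzyloxy)-2-[(2S)-4-{[2,4-bis(benzyloxy)-5,6-dimethylbenzoyl]oxy}-3-oxobutan-2-yl]-4-methoxy-3-methylbenzoate
Conditions: Dess–Martin periodinane, NaHCO3, CH2Cl2, 0 °C to rt
Reagents that add atoms: none
Why: Dess–Martin oxidation of the secondary alcohol with bicarbonate buffering; ligand exchange at iodine and internal proton removal need neither strong acid nor amine base, so the new α-aryl ketone should keep its C4 configuration.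

**Step 16**
Reactants: 28 benzyl 6-(benzyloxy)-2-[(2S)-4-{[2,4-bis(benzyloxy)-5,6-dimethylbenzoyl]oxy}-3-oxobutan-2-yl]-4-methoxy-3-methylbenzoate
Product: 30 [(3R,4S)-3,8-dihydroxy-6-methoxy-4,5-dimethyl-1-oxo-3,4-dihydro-1H-isochromen-3-yl]methyl 2,4-dihydroxy-5,6-dimethylbenzoate, via keto acid 29 (not isolated)
Conditions: H2 (1 atm), Pd/C, EtOAc, rt
Reagents that add atoms: none
Why: Hydrogenolysis of the three benzyl ethers and the benzyl ester under neutral conditions; the freed carboxylic acid adds to the activated α-acyloxy ketone (6-exo-trig hemiketalisation). Ring–chain equilibration should settle C3 as (R), with the hydroxyl axial (anomeric effect) and trans to the pseudoaxial C4 methyl; a non-alcoholic solvent avoids acetal exchange at the lactol.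

## Compound list

1 | 4,5-dimethylbenzene-1,3-diol | Cc1cc(O)cc(O)c1C | starting material
2 | [(2,4-dihydroxy-5,6-dimethylphenyl)methylidene]dimethylammonium chloride | C[N+](C)=Cc1c(O)cc(O)c(C)c1C.[Cl-] | intermediate (not isolated)
3 | 2,4-dihydroxy-5,6-dimethylbenzaldehyde | O=Cc1c(O)cc(O)c(C)c1C | intermediate
4 | 2,4-bis(benzyloxy)-5,6-dimethylbenzaldehyde | O=Cc1c(OCc2ccccc2)cc(OCc2ccccc2)c(C)c1C | intermediate
5 | 2,4-bis(benzyloxy)-5,6-dimethylbenzoic acid | OC(=O)c1c(OCc2ccccc2)cc(OCc2ccccc2)c(C)c1C | intermediate
6 | (E)-but-2-en-1-ol | C/C=C/CO | starting material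
7 | [(2S,3S)-3-methyloxiran-2-yl]methanol | C[C@@H]1O[C@H]1CO | intermediate
8 | ethynyltrimethylsilane | C#C[Si](C)(C)C | starting material
9 | lithium (trimethylsilyl)acetylide | [Li+].[C-]#C[Si](C)(C)C | intermediate (not isolated)
10 | diethyl[(trimethylsilyl)ethynyl]aluminium | CC[Al](CC)C#C[Si](C)(C)C | intermediate (not isolated)
11 | (2R,3S)-3-methyl-5-(trimethylsilyl)pent-4-yne-1,2-diol | C[Si](C)(C)C#C[C@H](C)[C@@H](O)CO | intermediate
12 | (2R,3S)-3-methylpent-4-yne-1,2-diol | C#C[C@H](C)[C@@H](O)CO | intermediate
13 | 2,4-bis(benzyloxy)-5,6-dimethylbenzoyl chloride | O=C(Cl)c1c(OCc2ccccc2)cc(OCc2ccccc2)c(C)c1C | intermediate (not isolated)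
14 | (2R,3S)-2-hydroxy-3-methylpent-4-yn-1-yl 2,4-bis(benzyloxy)-5,6-dimethylbenzoate | C#C[C@H](C)[C@@H](O)COC(=O)c1c(OCc2ccccc2)cc(OCc2ccccc2)c(C)c1C | intermediate
15 | (2R,3S)-3-methyl-2-(triethylsilyloxy)pent-4-yn-1-yl 2,4-bis(benzyloxy)-5,6-dimethylbenzoate | C#C[C@H](C)[C@@H](O[Si](CC)(CC)CC)COC(=O)c1c(OCc2ccccc2)cc(OCc2ccccc2)c(C)c1C | intermediate
16 | lithium acetylide of 15 | [Li+].[C-]#C[C@H](C)[C@@H](O[Si](CC)(CC)CC)COC(=O)c1c(OCc2ccccc2)cc(OCc2ccccc2)c(C)c1C | intermediate (not isolated)
17 | benzyl (4S,5R)-6-{[2,4-bis(benzyloxy)-5,6-dimethylbenzoyl]oxy}-4-methyl-5-(triethylsilyloxy)hex-2-ynoate | O=C(OCc1ccccc1)C#C[C@H](C)[C@@H](O[Si](CC)(CC)CC)COC(=O)c1c(OCc2ccccc2)cc(OCc2ccccc2)c(C)c1C | intermediate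
18 | methyl 3-oxopentanoate | CCC(=O)CC(=O)OC | starting material
19 | methyl 3,3-dimethoxypentanoate | CCC(OC)(OC)CC(=O)OC | intermediate (not isolated)
20 | methyl (2E)-3-methoxypent-2-enoate | CC/C(OC)=C\C(=O)OC | intermediate
21 | lithium (3Z)-1,3-dimethoxypenta-1,3-dien-1-olate | C/C=C(\OC)C=C(OC)[O-].[Li+] | intermediate (not isolated)
22 | (3Z)-1,3-dimethoxy-1-(trimethylsilyloxy)penta-1,3-diene | C/C=C(\OC)C=C(OC)O[Si](C)(C)C | intermediate
23 | benzyl 2-[(2S,3R)-4-{[2,4-bis(benzyloxy)-5,6-dimethylbenzoyl]oxy}-3-(triethylsilyloxy)butan-2-yl]-4,6-dimethoxy-3-methyl-6-(trimethylsilyloxy)cyclohexa-1,4-diene-1-carboxylate (ring C3 and C6 unassigned) | COC1=CC(OC)(O[Si](C)(C)C)C(C(=O)OCc2ccccc2)=C(C1C)[C@H](C)[C@@H](O[Si](CC)(CC)CC)COC(=O)c1c(OCc2ccccc2)cc(OCc2ccccc2)c(C)c1C | intermediate (not isolated)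
24 | benzyl 2-[(2S,3R)-4-{[2,4-bis(benzyloxy)-5,6-dimethylbenzoyl]oxy}-3-(triethylsilyloxy)butan-2-yl]-4-methoxy-3-methyl-6-(trimethylsilyloxy)benzoate | COc1cc(O[Si](C)(C)C)c(C(=O)OCc2ccccc2)c(c1C)[C@H](C)[C@@H](O[Si](CC)(CC)CC)COC(=O)c1c(OCc2ccccc2)cc(OCc2ccccc2)c(C)c1C | intermediate (not isolated)
25 | benzyl 2-[(2S,3R)-4-{[2,4-bis(benzyloxy)-5,6-dimethylbenzoyl]oxy}-3-(triethylsilyloxy)butan-2-yl]-6-hydroxy-4-methoxy-3-methylbenzoate | COc1cc(O)c(C(=O)OCc2ccccc2)c(c1C)[C@H](C)[C@@H](O[Si](CC)(CC)CC)COC(=O)c1c(OCc2ccccc2)cc(OCc2ccccc2)c(C)c1C | intermediate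
26 | benzyl 6-(benzyloxy)-2-[(2S,3R)-4-{[2,4-bis(benzyloxy)-5,6-dimethylbenzoyl]oxy}-3-(triethylsilyloxy)butan-2-yl]-4-methoxy-3-methylbenzoate | COc1cc(OCc2ccccc2)c(C(=O)OCc2ccccc2)c(c1C)[C@H](C)[C@@H](O[Si](CC)(CC)CC)COC(=O)c1c(OCc2ccccc2)cc(OCc2ccccc2)c(C)c1C | intermediate
27 | benzyl 6-(benzyloxy)-2-[(2S,3R)-4-{[2,4-bis(benzyloxy)-5,6-dimethylbenzoyl]oxy}-3-hydroxybutan-2-yl]-4-methoxy-3-methylbenzoate | COc1cc(OCc2ccccc2)c(C(=O)OCc2ccccc2)c(c1C)[C@H](C)[C@@H](O)COC(=O)c1c(OCc2ccccc2)cc(OCc2ccccc2)c(C)c1C | intermediate
28 | benzyl 6-(benzyloxy)-2-[(2S)-4-{[2,4-bis(benzyloxy)-5,6-dimethylbenzoyl]oxy}-3-oxobutan-2-yl]-4-methoxy-3-methylbenzoate | COc1cc(OCc2ccccc2)c(C(=O)OCc2ccccc2)c(c1C)[C@H](C)C(=O)COC(=O)c1c(OCc2ccccc2)cc(OCc2ccccc2)c(C)c1C | intermediate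
29 | 2-[(2S)-4-[(2,4-dihydroxy-5,6-dimethylbenzoyl)oxy]-3-oxobutan-2-yl]-6-hydroxy-4-methoxy-3-methylbenzoic acid | COc1cc(O)c(C(=O)O)c(c1C)[C@H](C)C(=O)COC(=O)c1c(O)cc(O)c(C)c1C | intermediate (not isolated)
30 | [(3R,4S)-3,8-dihydroxy-6-methoxy-4,5-dimethyl-1-oxo-3,4-dihydro-1H-isochromen-3-yl]methyl 2,4-dihydroxy-5,6-dimethylbenzoate | COc1cc(O)c2c(c1C)[C@H](C)[C@](O)(COC(=O)c1c(O)cc(O)c(C)c1C)OC2=O | target

## Step count and least certain steps

Total: 16 steps. Longest linear sequence: 11 steps (steps 4–9 and 12–16 from alcohol 6; the branch from resorcinol 1 through steps 1–3, 7–9 and 12–16 is equally long).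

**Step 12 (key step).** The most likely failure is low conversion, because both bond-forming carbons are substituted and the ynoate β-carbon is branched. Thermal breakdown of the diene (silyl migration from oxygen to carbon) and [2+2] or conjugate addition at its ketene-acetal double bond, which cannot aromatise, can then overtake the cycloaddition. High pressure (12 kbar, CH2Cl2, rt) is the first variation of conditions. The fallback changes the dienophile and sets out from alkyne 15. Deprotonation with LiN(SiMe3)2 (THF, −78 °C), formylation with DMF and a quench into aqueous KH2PO4 would give ynal (2R,3S)-3-methyl-6-oxo-2-(triethylsilyloxy)hex-4-yn-1-yl 2,4-bis(benzyloxy)-5,6-dimethylbenzoate F1. Its aldehyde-activated triple bond should take up diene 22 well below 100 °C with the same regiochemistry and give, after silica, salicylaldehyde (2R,3S)-3-(2-formyl-3-hydroxy-5-methoxy-6-methylphenyl)-2-(triethylsilyloxy)butyl 2,4-bis(benzyloxy)-5,6-dimethylbenzoate F2. Benzylation (BnBr, K2CO3, DMF) would give the benzyl ether (2R,3S)-3-[3-(benzyloxy)-2-formyl-5-methoxy-6-methylphenyl]-2-(triethylsilyloxy)butyl 2,4-bis(benzyloxy)-5,6-dimethylbenzoate F3. Pinnick oxidation would give 6-(benzyloxy)-2-[(2S,3R)-4-{[2,4-bis(benzyloxy)-5,6-dimethylbenzoyl]oxy}-3-(triethylsilyloxy)butan-2-yl]-4-methoxy-3-methylbenzoic acid F4, and alkylation of its carboxylate (BnBr, KHCO3, DMF) returns to the route at 26.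

**Step 5.** Regioselectivity may erode: attack at C2 gives the 1,3-diol, and ethyl transfer from aluminium can compete with alkynyl transfer. The fallback replaces chelation-directed delivery by external Lewis acid activation and sets out from epoxy alcohol 7. Silylation (t-BuMe2SiCl, imidazole) would give tert-butyldimethyl{[(2S,3S)-3-methyloxiran-2-yl]methoxy}silane F5. Acetylide 9 with BF3·OEt2 (THF, −78 °C) should open it at C3, the carbon remote from the electron-withdrawing, bulky silyloxymethyl group, with inversion, to give (2R,3S)-1-(tert-butyldimethylsilyloxy)-3-methyl-5-(trimethylsilyl)pent-4-yn-2-ol F6. Bu4NF removes both silyl groups and returns to the route at 12.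

**Step 7.** The hindered acyl chloride may acylate sluggishly, and forcing it can cost primary over secondary discrimination and lead to diacylation. The fallback makes the ester bond by O-alkylation of the carboxylate and sets out from diol 12. Primary-selective tosylation (TsCl, Et3N, Bu2SnO cat.) would give (2R,3S)-2-hydroxy-3-methylpent-4-yn-1-yl 4-methylbenzenesulfonate F7. Acid 5 with Cs2CO3 in DMF should displace the tosylate at the primary carbon, directly or through the terminal epoxide, which the carboxylate opens at the same carbon; either path returns to the route at 14.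

**Step 9.** Any excess base or warming can cause propargyl–allenyl isomerisation of the product ynoate, with loss of the C4 configuration; a second acetylide can also add to the new ester. The fallback avoids carbanions and runs from 15 straight to 17: oxidative alkoxycarbonylation of the terminal alkyne (PdCl2 cat., CuCl2, NaOAc, CO 1 atm, benzyl alcohol, rt).

**Step 14.** The freed C3 hydroxyl can lactonise onto the ring A benzyl ester, which would fix C3 irreversibly at the wrong oxidation level, or the ring B acyl group can migrate to it. The fallback never accumulates the free alcohol and runs from 26 straight to 28: oxidative desilylation with IBX in DMSO at rt, which cleaves triethylsilyl ethers and oxidises the alcohol as it is released; the phenol benzylated in step 13 makes this compatible.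

## Further compounds

F1 | step 12 | (2R,3S)-3-methyl-6-oxo-2-(triethylsilyloxy)hex-4-yn-1-yl 2,4-bis(benzyloxy)-5,6-dimethylbenzoate | O=CC#C[C@H](C)[C@@H](O[Si](CC)(CC)CC)COC(=O)c1c(OCc2ccccc2)cc(OCc2ccccc2)c(C)c1C
F2 | step 12 | (2R,3S)-3-(2-formyl-3-hydroxy-5-methoxy-6-methylphenyl)-2-(triethylsilyloxy)butyl 2,4-bis(benzyloxy)-5,6-dimethylbenzoate | COc1cc(O)c(C=O)c(c1C)[C@H](C)[C@@H](O[Si](CC)(CC)CC)COC(=O)c1c(OCc2ccccc2)cc(OCc2ccccc2)c(C)c1C
F3 | step 12 | (2R,3S)-3-[3-(benzyloxy)-2-formyl-5-methoxy-6-methylphenyl]-2-(triethylsilyloxy)butyl 2,4-bis(benzyloxy)-5,6-dimethylbenzoate | COc1cc(OCc2ccccc2)c(C=O)c(c1C)[C@H](C)[C@@H](O[Si](CC)(CC)CC)COC(=O)c1c(OCc2ccccc2)cc(OCc2ccccc2)c(C)c1C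
F4 | step 12 | 6-(benzyloxy)-2-[(2S,3R)-4-{[2,4-bis(benzyloxy)-5,6-dimethylbenzoyl]oxy}-3-(triethylsilyloxy)butan-2-yl]-4-methoxy-3-methylbenzoic acid | COc1cc(OCc2ccccc2)c(C(=O)O)c(c1C)[C@H](C)[C@@H](O[Si](CC)(CC)CC)COC(=O)c1c(OCc2ccccc2)cc(OCc2ccccc2)c(C)c1C
F5 | step 5 | tert-butyldimethyl{[(2S,3S)-3-methyloxiran-2-yl]methoxy}silane | C[C@@H]1O[C@H]1CO[Si](C)(C)C(C)(C)C
F6 | step 5 | (2R,3S)-1-(tert-butyldimethylsilyloxy)-3-methyl-5-(trimethylsilyl)pent-4-yn-2-ol | C[Si](C)(C)C#C[C@H](C)[C@@H](O)CO[Si](C)(C)C(C)(C)C
F7 | step 7 | (2R,3S)-2-hydroxy-3-methylpent-4-yn-1-yl 4-methylbenzenesulfonate | C#C[C@H](C)[C@@H](O)COS(=O)(=O)c1ccc(C)cc1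
F0 | step 9 | none | none
F0 | step 14 | none | none
A1 | alternative 1 | benzyl 2-[(1S)-1-[(4S)-2,2-dimethyl-1,3-dioxolan-4-yl]ethyl]-4,6-dihydroxy-3-methylbenzoate | Cc1c(O)cc(O)c(C(=O)OCc2ccccc2)c1[C@H](C)[C@H]1COC(C)(C)O1
A2 | alternative 1 | 6-[(5R)-5-[(4S)-2,2-dimethyl-1,3-dioxolan-4-yl]-3-methyl-2,4-dioxohexyl]-2,2-dimethyl-4H-1,3-dioxin-4-one | CC1(C)OC(=O)C=C(CC(=O)C(C)C(=O)[C@H](C)[C@H]2COC(C)(C)O2)O1
A3 | alternative 2 | [(3R,4S)-8-(benzyloxy)-3-hydroxy-6-methoxy-4,5-dimethyl-1-oxo-3,4-dihydro-1H-isochromen-3-yl]methyl 2,4-bis(benzyloxy)-5,6-dimethylbenzoate | COc1cc(OCc3ccccc3)c2c(c1C)[C@H](C)[C@](O)(COC(=O)c1c(OCc3ccccc3)cc(OCc3ccccc3)c(C)c1C)OC2=O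
A4 | alternative 2 | [(2S,3S)-7-(benzyloxy)-2-hydroxy-5-methoxy-3,4-dimethyl-1-oxo-2,3-dihydro-1H-inden-2-yl]methyl 2,4-bis(benzyloxy)-5,6-dimethylbenzoate | COc1cc(OCc3ccccc3)c2c(c1C)[C@H](C)[C@](O)(COC(=O)c1c(OCc3ccccc3)cc(OCc3ccccc3)c(C)c1C)C2=O
A5 | alternative 3 | benzyl 6-(benzyloxy)-2-[(2S)-4-[(2,4-dihydroxy-5,6-dimethylbenzoyl)oxy]-3-oxobutan-2-yl]-4-methoxy-3-methylbenzoate | COc1cc(OCc2ccccc2)c(C(=O)OCc2ccccc2)c(c1C)[C@H](C)C(=O)COC(=O)c1c(O)cc(O)c(C)c1C
A6 | alternative 3 | benzyl 6-(benzyloxy)-2-[(2S)-4-(but-2-ynoyloxy)-3-oxobutan-2-yl]-4-methoxy-3-methylbenzoate | COc1cc(OCc2ccccc2)c(C(=O)OCc2ccccc2)c(c1C)[C@H](C)C(=O)COC(=O)C#CC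
A7 | alternative 3 | (3Z)-1-methoxy-1,3-bis(trimethylsilyloxy)penta-1,3-diene | C/C=C(\O[Si](C)(C)C)C=C(OC)O[Si](C)(C)C
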